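**Plan**

Carotenoid numbering is used: ε-ring C1'–C6' (C1' gem-dimethyl, C3' carbinol, C5' methyl-bearing alkene carbon, C6' chain-bearing), β-ring C1–C6, chain C7–C15 and C15'–C7'. The retrosynthesis cuts C7'=C8' (Julia–Kocienski olefination), C6–C7 (Sonogashira coupling) and C7≡C8 (aldehyde-to-alkyne homologation), and inside the ε-ring C1'–C2' and C5'–C6'.
Forward, the ε-ring is the only ring that is closed: a Robinson annulation of 2-methylpropanal (C6', C1' and its two methyls) with pent-1-en-3-one (C2', C3', C4', C5' and its methyl) gives an achiral enone. The β-ring is bought as actinol, and the chain is joined as C9 triflate + C1 + C20 dialdehyde, then C30 aldehyde + C10 sulfone.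
Enabling feature: in the ε-ring the methyl-bearing sp2 carbon C5' lies between C4' and C6', and the quaternary C1' lies between C6' and C2'. With the double bond written as C5'=C6' and a carbonyl on C4', the ring is 2,4,4-trimethylcyclohex-2-enone, whose C1'–C2' bond is a Michael bond and whose C5'=C6' bond is an aldol bond; a later [2,3] shift returns the double bond to C4'=C5'.
Stereochemistry: C3 comes from actinol. C4' is set by a Corey–Bakshi–Shibata (CBS) reduction and carried to C6' by a suprafacial Wittig–Still [2,3] rearrangement that also adds C7'. C3' is set by allylic oxidation and a second CBS reduction. The alkene geometry comes from all-E crocetindial and the E-selective olefination.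

Key step: step 1

Remark (assumption): all-E crocetindial and (4R,6R)-actinol are taken as purchasable building blocks.

**Route**

Step 1
Reactants: 1 2-methylpropanal; 2 pent-1-en-3-one
Product: 5 2,4,4-trimethylcyclohex-2-en-1-one, via 2,2-dimethyl-5-oxoheptanal 3 (not isolated), via 3-hydroxy-2,4,4-trimethylcyclohexan-1-one 4 (not isolated)
Conditions: H2SO4 (cat.), toluene, 45 °C, then reflux with a Dean–Stark trap
Reagents that add atoms: none
Why: Acid-catalysed Michael addition of the enol of 1 to the β-carbon of protonated 2 makes the C1'–C2' bond and the quaternary C1' of keto aldehyde 3, and the enol of the ethyl ketone then adds to the aldehyde and loses water, which closes C5'=C6'. The closest known reaction type is the acid-mediated Robinson annulation of α-branched aldehydes with alkyl vinyl ketones to 4,4-disubstituted cyclohex-2-enones. The six-membered ring closes by a 6-(enolendo)-exo-trig aldol addition followed by dehydration into conjugation. No stereocenter survives: the two centers of aldol 4 are erased on dehydration and enone 5 is achiral by design, because the configuration is put in afterwards at C4' by a reagent and then moved to C6'. The selectivity needed is constitutional and is secured by the substrates: 1 has a single α-hydrogen, so it can only be the Michael donor and cannot condense with itself, and of the two enols of the ketone in 3 only the one toward the ethyl group reaches the aldehyde through a six-membered ring, the other would give a four-membered ring. Removal of water drives the sequence to 5.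

Step 2
Reactants: 5 2,4,4-trimethylcyclohex-2-en-1-one
Product: 6 (1S)-2,4,4-trimethylcyclohex-2-en-1-ol
Conditions: (R)-Me-CBS catalyst [(R)-1-methyl-3,3-diphenyltetrahydro-1H,3H-pyrrolo[1,2-c][1,3,2]oxazaborole, 10 mol %], BH3·SMe2, THF, −20 °C; then MeOH
Reagents that add atoms: none
Why: Corey–Bakshi–Shibata reduction, in which the ketone binds to the catalyst boron anti to the larger α-methyl-alkenyl arm and the catalyst-bound borane delivers hydride to one face, which with the (R)-catalyst should give the (S) carbinol at C4', the control element for C6'.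

Step 3
Reactants: 6 (1S)-2,4,4-trimethylcyclohex-2-en-1-ol
Product: 7 tributyl({[(1S)-2,4,4-trimethylcyclohex-2-en-1-yl]oxy}methyl)stannane
Conditions: KH, THF, 0 °C; then Bu3SnCH2I, 0 °C → rt
Reagents that add atoms: tributyl(iodomethyl)stannane, CCCC[Sn](CCCC)(CCCC)CI
Why: Williamson ether synthesis of the potassium alkoxide with the primary iodide, which leaves the carbinol center untouched.

Step 4
Reactants: 7 tributyl({[(1S)-2,4,4-trimethylcyclohex-2-en-1-yl]oxy}methyl)stannane
Product: 9 [(1R)-2,6,6-trimethylcyclohex-2-en-1-yl]methanol, via lithiomethyl ether 8 (not isolated)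
Conditions: nBuLi, THF, −78 → −30 °C; then aq. NH4Cl
Reagents that add atoms: none
Why: Tin–lithium exchange gives the α-alkoxy organolithium 8, which undergoes the [2,3]-Wittig (Wittig–Still) rearrangement through a five-membered envelope transition state, so that the new C6'–C7' bond forms on the ring face from which the C4'–O bond leaves (S at C4' becomes R at C6') while the double bond moves to C4'=C5'.

Step 5
Reactants: 9 [(1R)-2,6,6-trimethylcyclohex-2-en-1-yl]methanol
Product: 10 1-phenyl-5-({[(1R)-2,6,6-trimethylcyclohex-2-en-1-yl]methyl}sulfanyl)-1H-tetrazole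
Conditions: 1-phenyl-1H-tetrazole-5-thiol, PPh3, diisopropyl azodicarboxylate, THF, 0 °C → rt
Reagents that add atoms: 1-phenyl-1H-tetrazole-5-thiol, Sc1nnnn1-c1ccccc1
Why: Mitsunobu thioetherification of the primary alcohol with the acidic heteroaryl thiol, which does not involve a stereocenter.

Step 6
Reactants: 10 1-phenyl-5-({[(1R)-2,6,6-trimethylcyclohex-2-en-1-yl]methyl}sulfanyl)-1H-tetrazole
Product: 11 1-phenyl-5-({[(1R)-2,6,6-trimethylcyclohex-2-en-1-yl]methyl}sulfonyl)-1H-tetrazole
Conditions: (NH4)6Mo7O24·4H2O (10 mol %), 30% H2O2, EtOH, 0 °C → rt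
Reagents that add atoms: hydrogen peroxide, OO
Why: Molybdate-catalysed oxidation of the sulfide with hydrogen peroxide goes on to the sulfone and is known to spare trisubstituted alkenes.

Step 7
Reactants: 11 1-phenyl-5-({[(1R)-2,6,6-trimethylcyclohex-2-en-1-yl]methyl}sulfonyl)-1H-tetrazole
Product: 12 (4R)-3,5,5-trimethyl-4-{[(1-phenyl-1H-tetrazol-5-yl)sulfonyl]methyl}cyclohex-2-en-1-one
Conditions: Rh2(C6H10NO)4 (dirhodium tetracaprolactamate, 1 mol %), 70% aq. tBuOOH, 1,2-dichloroethane, 40 °C
Reagents that add atoms: tert-butyl hydroperoxide, CC(C)(C)OO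
Why: Radical allylic oxidation by tert-butylperoxyl radicals should attack the secondary allylic CH2 (C3') next to the unsubstituted alkene carbon in preference to the hindered tertiary C6'–H and the methyl group, as in the oxidation of 1-methylcyclohexene to 3-methylcyclohex-2-enone, and the base-free medium avoids loss of sulfinate from the γ-acidic enone.

Step 8
Reactants: 12 (4R)-3,5,5-trimethyl-4-{[(1-phenyl-1H-tetrazol-5-yl)sulfonyl]methyl}cyclohex-2-en-1-one
Product: 13 (1R,4R)-3,5,5-trimethyl-4-{[(1-phenyl-1H-tetrazol-5-yl)sulfonyl]methyl}cyclohex-2-en-1-ol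
Conditions: (S)-Me-CBS catalyst (enantiomer of the catalyst of step 2, 20 mol %), BH3·SMe2, THF, −30 °C; then MeOH
Reagents that add atoms: none
Why: Corey–Bakshi–Shibata reduction in which the conjugated alkene arm acts as the large group, so that the (S)-catalyst should deliver hydride to the face of C3' cis to the C6' side chain and give the (3'R) carbinol trans to that chain.

Step 9
Reactants: 13 (1R,4R)-3,5,5-trimethyl-4-{[(1-phenyl-1H-tetrazol-5-yl)sulfonyl]methyl}cyclohex-2-en-1-ol
Product: 14 5-({[(1R,4R)-4-{[tert-butyl(dimethyl)silyl]oxy}-2,6,6-trimethylcyclohex-2-en-1-yl]methyl}sulfonyl)-1-phenyl-1H-tetrazole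
Conditions: TBSCl, imidazole, DMF, rt
Reagents that add atoms: tert-butyl(chloro)dimethylsilane, CC(C)(C)[Si](C)(C)Cl
Why: Standard silylation of the secondary allylic alcohol, which masks it against the base of the olefination.

Step 10
Reactants: 15 (4R,6R)-4-hydroxy-2,2,6-trimethylcyclohexan-1-one (actinol)
Product: 16 (4R,6R)-4-{[tert-butyl(dimethyl)silyl]oxy}-2,2,6-trimethylcyclohexan-1-one
Conditions: TBSCl, imidazole, DMF, rt
Reagents that add atoms: tert-butyl(chloro)dimethylsilane, CC(C)(C)[Si](C)(C)Cl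
Why: Standard silylation of the secondary alcohol, which leaves both stereocenters of actinol untouched.

Step 11
Reactants: 16 (4R,6R)-4-{[tert-butyl(dimethyl)silyl]oxy}-2,2,6-trimethylcyclohexan-1-one
Product: 17 (4R)-4-{[tert-butyl(dimethyl)silyl]oxy}-2,6,6-trimethylcyclohex-1-en-1-yl trifluoromethanesulfonate
Conditions: LiN(iPr)2, THF, −78 → 0 °C; PhNTf2, −78 °C → rt; aq. NH4Cl
Reagents that add atoms: N-phenylbis(trifluoromethanesulfonimide), O=S(=O)(N(c1ccccc1)S(=O)(=O)C(F)(F)F)C(F)(F)F
Why: The ketone has an α-hydrogen only on the methyl-bearing carbon (the other α-carbon is quaternary), so deprotonation gives a single tetrasubstituted enolate that is O-sulfonylated to the enol triflate, whereby that center becomes sp2 and the (R) carbinol carbon becomes C3 of the target.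

Step 12
Reactants: 18 (2E,4E,6E,8E,10E,12E,14E)-2,6,11,15-tetramethylhexadeca-2,4,6,8,10,12,14-heptaenedial (crocetindial)
Product: 19 (2E,4E,6E,8E,10E,12E,14E)-2,6,11,15-tetramethylheptadeca-2,4,6,8,10,12,14-heptaen-16-ynal
Conditions: Me3SiCHN2, LiN(iPr)2, THF, −78 °C; added to 18 (2.5 equiv), THF, −78 °C → rt; aq. NH4Cl; argon, dark
Reagents that add atoms: (trimethylsilyl)diazomethane, C[Si](C)(C)C=[N+]=[N-]
Why: Colvin rearrangement, in which the lithiated silyl diazomethane adds to one aldehyde group, lithium trimethylsilanolate is lost and the diazoalkene loses N2 and rearranges by a 1,2-hydrogen shift to the terminal alkyne under aprotic conditions that tolerate enals, while the excess of the symmetrical dialdehyde favours single homologation and the all-E geometry is not touched.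

Step 13
Reactants: 17 (4R)-4-{[tert-butyl(dimethyl)silyl]oxy}-2,6,6-trimethylcyclohex-1-en-1-yl trifluoromethanesulfonate; 19 (2E,4E,6E,8E,10E,12E,14E)-2,6,11,15-tetramethylheptadeca-2,4,6,8,10,12,14-heptaen-16-ynal
Product: 20 (2E,4E,6E,8E,10E,12E,14E)-17-[(4R)-4-{[tert-butyl(dimethyl)silyl]oxy}-2,6,6-trimethylcyclohex-1-en-1-yl]-2,6,11,15-tetramethylheptadeca-2,4,6,8,10,12,14-heptaen-16-ynal
Conditions: Pd(PPh3)4 (5 mol %), CuI (10 mol %), iPr2NH, THF, rt; argon, dark
Reagents that add atoms: none
Why: Sonogashira coupling of the terminal alkyne with the alkenyl triflate forms the C6–C7 bond under mild amine conditions that leave the aldehyde, the silyl ether and the polyene untouched.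

Step 14
Reactants: 14 5-({[(1R,4R)-4-{[tert-butyl(dimethyl)silyl]oxy}-2,6,6-trimethylcyclohex-2-en-1-yl]methyl}sulfonyl)-1-phenyl-1H-tetrazole; 20 the C30 aldehyde of step 13
Product: 21 (3R,3'R,6'R)-3,3'-bis{[tert-butyl(dimethyl)silyl]oxy}-7,8-didehydro-β,ε-carotene (all-E)
Conditions: KN(SiMe3)2, THF, −78 °C; then 20, −78 °C → rt; aq. NH4Cl; argon, dark
Reagents that add atoms: none
Why: Julia–Kocienski olefination, in which the sulfonyl carbanion adds to the aldehyde, the tetrazolyl group migrates from sulfur to oxygen (Smiles rearrangement) and anti-elimination of SO2 and the tetrazololate should give the (E)-C7'=C8' bond, favoured by the bulky branched sulfone, while C6' is not acidified and keeps its configuration.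

Step 15
Reactants: 21 (3R,3'R,6'R)-3,3'-bis{[tert-butyl(dimethyl)silyl]oxy}-7,8-didehydro-β,ε-carotene
Product: 22 (3R,3'R,6'R)-7,8-didehydro-β,ε-carotene-3,3'-diol (the target)
Conditions: Bu4NF, THF, 0 °C → rt; aq. NH4Cl; argon, dark
Reagents that add atoms: none
Why: Fluoride cleaves both silyl ethers under conditions to which the polyene, the alkyne and the allylic alcohol are stable, which should give the target.

**Compound list**

1 | 2-methylpropanal | CC(C)C=O | starting material
2 | pent-1-en-3-one | CCC(=O)C=C | starting material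
3 | 2,2-dimethyl-5-oxoheptanal | CCC(=O)CCC(C)(C)C=O | intermediate
4 | 3-hydroxy-2,4,4-trimethylcyclohexan-1-one (racemic, both diastereomers) | CC1C(O)C(C)(C)CCC1=O | intermediate
5 | 2,4,4-trimethylcyclohex-2-en-1-one | CC1=CC(C)(C)CCC1=O | intermediate
6 | (1S)-2,4,4-trimethylcyclohex-2-en-1-ol | CC1=CC(C)(C)CC[C@@H]1O | intermediate
7 | tributyl({[(1S)-2,4,4-trimethylcyclohex-2-en-1-yl]oxy}methyl)stannane | CC1=CC(C)(C)CC[C@@H]1OC[Sn](CCCC)(CCCC)CCCC | intermediate
8 | ({[(1S)-2,4,4-trimethylcyclohex-2-en-1-yl]oxy}methyl)lithium | CC1=CC(C)(C)CC[C@@H]1OC[Li] | intermediate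
9 | [(1R)-2,6,6-trimethylcyclohex-2-en-1-yl]methanol | CC1=CCCC(C)(C)[C@H]1CO | intermediate
10 | 1-phenyl-5-({[(1R)-2,6,6-trimethylcyclohex-2-en-1-yl]methyl}sulfanyl)-1H-tetrazole | CC1=CCCC(C)(C)[C@H]1CSc1nnnn1-c1ccccc1 | intermediate
11 | 1-phenyl-5-({[(1R)-2,6,6-trimethylcyclohex-2-en-1-yl]methyl}sulfonyl)-1H-tetrazole | CC1=CCCC(C)(C)[C@H]1CS(=O)(=O)c1nnnn1-c1ccccc1 | intermediate
12 | (4R)-3,5,5-trimethyl-4-{[(1-phenyl-1H-tetrazol-5-yl)sulfonyl]methyl}cyclohex-2-en-1-one | CC1=CC(=O)CC(C)(C)[C@H]1CS(=O)(=O)c1nnnn1-c1ccccc1 | intermediate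
13 | (1R,4R)-3,5,5-trimethyl-4-{[(1-phenyl-1H-tetrazol-5-yl)sulfonyl]methyl}cyclohex-2-en-1-ol | CC1=C[C@H](O)CC(C)(C)[C@H]1CS(=O)(=O)c1nnnn1-c1ccccc1 | intermediate
14 | 5-({[(1R,4R)-4-{[tert-butyl(dimethyl)silyl]oxy}-2,6,6-trimethylcyclohex-2-en-1-yl]methyl}sulfonyl)-1-phenyl-1H-tetrazole | CC1=C[C@H](O[Si](C)(C)C(C)(C)C)CC(C)(C)[C@H]1CS(=O)(=O)c1nnnn1-c1ccccc1 | intermediate
15 | (4R,6R)-4-hydroxy-2,2,6-trimethylcyclohexan-1-one (actinol) | O=C1C(C)(C)C[C@H](O)C[C@H]1C | starting material
16 | (4R,6R)-4-{[tert-butyl(dimethyl)silyl]oxy}-2,2,6-trimethylcyclohexan-1-one | O=C1C(C)(C)C[C@H](O[Si](C)(C)C(C)(C)C)C[C@H]1C | intermediate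
17 | (4R)-4-{[tert-butyl(dimethyl)silyl]oxy}-2,6,6-trimethylcyclohex-1-en-1-yl trifluoromethanesulfonate | CC1=C(OS(=O)(=O)C(F)(F)F)C(C)(C)C[C@H](O[Si](C)(C)C(C)(C)C)C1 | intermediate
18 | (2E,4E,6E,8E,10E,12E,14E)-2,6,11,15-tetramethylhexadeca-2,4,6,8,10,12,14-heptaenedial (crocetindial) | O=C/C(C)=C/C=C/C(C)=C/C=C/C=C(C)/C=C/C=C(\C)C=O | starting material
19 | (2E,4E,6E,8E,10E,12E,14E)-2,6,11,15-tetramethylheptadeca-2,4,6,8,10,12,14-heptaen-16-ynal | O=C/C(C)=C/C=C/C(C)=C/C=C/C=C(C)/C=C/C=C(\C)C#C | intermediate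
20 | (2E,4E,6E,8E,10E,12E,14E)-17-[(4R)-4-{[tert-butyl(dimethyl)silyl]oxy}-2,6,6-trimethylcyclohex-1-en-1-yl]-2,6,11,15-tetramethylheptadeca-2,4,6,8,10,12,14-heptaen-16-ynal | O=C/C(C)=C/C=C/C(C)=C/C=C/C=C(C)/C=C/C=C(\C)C#CC1=C(C)C[C@@H](O[Si](C)(C)C(C)(C)C)CC1(C)C | intermediate
21 | (3R,3'R,6'R)-3,3'-bis{[tert-butyl(dimethyl)silyl]oxy}-7,8-didehydro-β,ε-carotene (all-E) | CC1=C[C@H](O[Si](C)(C)C(C)(C)C)CC(C)(C)[C@H]1/C=C/C(C)=C/C=C/C(C)=C/C=C/C=C(C)/C=C/C=C(\C)C#CC1=C(C)C[C@@H](O[Si](C)(C)C(C)(C)C)CC1(C)C | intermediate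
22 | (3R,3'R,6'R)-7,8-didehydro-β,ε-carotene-3,3'-diol (all-E) | CC1=C[C@H](O)CC(C)(C)[C@H]1/C=C/C(C)=C/C=C/C(C)=C/C=C/C=C(C)/C=C/C=C(\C)C#CC1=C(C)C[C@@H](O)CC1(C)C | target

**Step count and risks**

Total step count: 15. Longest linear sequence: 11 steps (steps 1 to 9, 14 and 15).

The three steps most likely to fail:

Step 4. The α-alkoxy organolithium may undergo a [1,2]-shift or be protonated before it reaches C6', which lies next to the quaternary C1'. The fallback sets out from 6 and returns at 9. Phenyl isocyanate should give (1S)-2,4,4-trimethylcyclohex-2-en-1-yl N-phenylcarbamate F1. Deprotonation with nBuLi, then CuI and ClMgCH2SiMe2(OiPr), should deliver the silylmethyl group from the carbamate-bound copper to C6' on the face of the leaving oxygen (carbamate-directed syn-SN2' substitution), giving dimethyl(propan-2-yloxy){[(1R)-2,6,6-trimethylcyclohex-2-en-1-yl]methyl}silane F2. Tamao oxidation (H2O2, KF, KHCO3, THF/MeOH) then turns the C–Si bond into the C–O bond of 9.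

Step 8. Facial selectivity may be poor or reversed, because the two arms of the ketone are similar in size and the ring has its own bias from the axial methyl on C1' and the C6' side chain. The fallback sets out from 12 and returns at 13. A Luche reduction (NaBH4, CeCl3·7H2O, MeOH) is run without a chiral reagent, and the cis alcohol (1S,4R)-3,5,5-trimethyl-4-{[(1-phenyl-1H-tetrazol-5-yl)sulfonyl]methyl}cyclohex-2-en-1-ol F3 is taken, after chromatography if it forms as part of a mixture. It is inverted at the carbinol carbon by a Mitsunobu reaction with 4-nitrobenzoic acid to (1R,4R)-3,5,5-trimethyl-4-{[(1-phenyl-1H-tetrazol-5-yl)sulfonyl]methyl}cyclohex-2-en-1-yl 4-nitrobenzoate F4, and methanolysis (K2CO3, MeOH, 0 °C) gives 13.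

Step 12. Both aldehyde groups may react, the lithiated diazo compound may add in a conjugate sense to the polyenal, or the terminal polyenyne may decompose. The fallback sets out from 17 and returns at 20, bringing the alkyne in ready-made and building the chain by Wittig reactions (C15 + C10 + C5). Sonogashira coupling of 17 with commercial (2E)-3-methylpent-2-en-4-yn-1-ol should give (2E)-5-[(4R)-4-{[tert-butyl(dimethyl)silyl]oxy}-2,6,6-trimethylcyclohex-1-en-1-yl]-3-methylpent-2-en-4-yn-1-ol F5. PPh3·HBr in CH2Cl2 converts it into [(2E)-5-[(4R)-4-{[tert-butyl(dimethyl)silyl]oxy}-2,6,6-trimethylcyclohex-1-en-1-yl]-3-methylpent-2-en-4-yn-1-yl]triphenylphosphonium bromide F6. Its ylide (NaOMe) reacts with an excess of 2,7-dimethylocta-2,4,6-trienedial to give, after separation of the isomers at the new C11=C12 bond, (2E,4E,6E,8E,10E)-13-[(4R)-4-{[tert-butyl(dimethyl)silyl]oxy}-2,6,6-trimethylcyclohex-1-en-1-yl]-2,7,11-trimethyltrideca-2,4,6,8,10-pentaen-12-ynal F7. A second Wittig reaction with [(2E)-4,4-dimethoxy-3-methylbut-2-en-1-yl]triphenylphosphonium chloride gives (2E,4E,6E,8E,10E,12E,14E)-17-[(4R)-4-{[tert-butyl(dimethyl)silyl]oxy}-2,6,6-trimethylcyclohex-1-en-1-yl]-1,1-dimethoxy-2,6,11,15-tetramethylheptadeca-2,4,6,8,10,12,14-heptaen-16-yne F8, and mild acid hydrolysis of the acetal gives 20.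

**Further compounds**

F1 | step 4 | (1S)-2,4,4-trimethylcyclohex-2-en-1-yl N-phenylcarbamate | CC1=CC(C)(C)CC[C@@H]1OC(=O)Nc1ccccc1
F2 | step 4 | dimethyl(propan-2-yloxy){[(1R)-2,6,6-trimethylcyclohex-2-en-1-yl]methyl}silane | CC1=CCCC(C)(C)[C@H]1C[Si](C)(C)OC(C)C
F3 | step 8 | (1S,4R)-3,5,5-trimethyl-4-{[(1-phenyl-1H-tetrazol-5-yl)sulfonyl]methyl}cyclohex-2-en-1-ol | CC1=C[C@@H](O)CC(C)(C)[C@H]1CS(=O)(=O)c1nnnn1-c1ccccc1
F4 | step 8 | (1R,4R)-3,5,5-trimethyl-4-{[(1-phenyl-1H-tetrazol-5-yl)sulfonyl]methyl}cyclohex-2-en-1-yl 4-nitrobenzoate | CC1=C[C@H](OC(=O)c2ccc(cc2)[N+](=O)[O-])CC(C)(C)[C@H]1CS(=O)(=O)c1nnnn1-c1ccccc1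
F5 | step 12 | (2E)-5-[(4R)-4-{[tert-butyl(dimethyl)silyl]oxy}-2,6,6-trimethylcyclohex-1-en-1-yl]-3-methylpent-2-en-4-yn-1-ol | OC/C=C(\C)C#CC1=C(C)C[C@@H](O[Si](C)(C)C(C)(C)C)CC1(C)C
F6 | step 12 | [(2E)-5-[(4R)-4-{[tert-butyl(dimethyl)silyl]oxy}-2,6,6-trimethylcyclohex-1-en-1-yl]-3-methylpent-2-en-4-yn-1-yl]triphenylphosphonium bromide | C(/C=C(\C)C#CC1=C(C)C[C@@H](O[Si](C)(C)C(C)(C)C)CC1(C)C)[P+](c1ccccc1)(c1ccccc1)c1ccccc1.[Br-]
F7 | step 12 | (2E,4E,6E,8E,10E)-13-[(4R)-4-{[tert-butyl(dimethyl)silyl]oxy}-2,6,6-trimethylcyclohex-1-en-1-yl]-2,7,11-trimethyltrideca-2,4,6,8,10-pentaen-12-ynal | O=C/C(C)=C/C=C/C=C(C)/C=C/C=C(\C)C#CC1=C(C)C[C@@H](O[Si](C)(C)C(C)(C)C)CC1(C)C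
F8 | step 12 | (2E,4E,6E,8E,10E,12E,14E)-17-[(4R)-4-{[tert-butyl(dimethyl)silyl]oxy}-2,6,6-trimethylcyclohex-1-en-1-yl]-1,1-dimethoxy-2,6,11,15-tetramethylheptadeca-2,4,6,8,10,12,14-heptaen-16-yne | COC(OC)/C(C)=C/C=C/C(C)=C/C=C/C=C(C)/C=C/C=C(\C)C#CC1=C(C)C[C@@H](O[Si](C)(C)C(C)(C)C)CC1(C)C
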